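**Retrosynthetic overview**
1. Target 14 ⇐ global O‑debenzylation of the tetra‑O‑benzyl biflavone 13; the 4'‑OMe group stays.
2. 13 ⇐ C8–O diaryl ether bond, made last by a new one‑flask C8–H aryloxylation of flavone 5 with phenol 9 (through a C8 λ3‑iodane carrying a trimethoxyphenyl dummy ligand).
3. 5 and 9 ⇐ I2/DMSO oxidative cyclisation of the 2'-hydroxychalcones 4 and 7; each pyranone ring is closed on its own half before the coupling.
4. 4 and 7 ⇐ Claisen–Schmidt condensation of the common acetophenone 2 with 4‑methoxybenzaldehyde or 4‑(methoxymethoxy)benzaldehyde; 2 ⇐ phloroacetophenone + BnBr.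
5. Ring order: A rings are bought (phloroacetophenone), the two C rings are formed separately, and the two finished flavones are joined at the end.

Assumption: the target has no stereocentre and no configurationally stable axis, so it is achiral and "single enantiomer" needs no stereocontrol; the only stereo‑descriptor in the route is the E geometry of the chalcones.

**Step 1**
Reactants: 1 1-(2,4,6-trihydroxyphenyl)ethan-1-one
Product: 2 1-[2,4-bis(benzyloxy)-6-hydroxyphenyl]ethan-1-one
Conditions: BnBr (2.1 equiv), K2CO3 (2.2 equiv), DMF, 0 °C → rt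
Reagents that add atoms: benzyl bromide BrCc1ccccc1
Why: Williamson etherification of the 4‑OH and one ortho‑OH; the remaining ortho‑OH is hydrogen‑bonded to the acetyl carbonyl and far less nucleophilic, so alkylation stops at the dibenzyl ether.

**Step 2**
Reactants: 2 1-[2,4-bis(benzyloxy)-6-hydroxyphenyl]ethan-1-one; 3 4-methoxybenzaldehyde
Product: 4 (E)-1-[2,4-bis(benzyloxy)-6-hydroxyphenyl]-3-(4-methoxyphenyl)prop-2-en-1-one
Conditions: KOH (50% aq.), EtOH/THF, rt, 24 h
Reagents that add atoms: none
Why: Claisen–Schmidt (crossed aldol) condensation of the methyl ketone enolate with a non‑enolisable aldehyde, with E1cB dehydration giving the thermodynamically favoured E enone; benzyl ethers are inert to base.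

**Step 3**
Reactants: 4 (E)-1-[2,4-bis(benzyloxy)-6-hydroxyphenyl]-3-(4-methoxyphenyl)prop-2-en-1-one
Product: 5 5,7-bis(benzyloxy)-2-(4-methoxyphenyl)-4H-chromen-4-one
Conditions: I2 (10 mol%), DMSO, 130 °C
Reagents that add atoms: none
Why: I2/DMSO oxidative cyclisation of a 2'-hydroxychalcone (6‑endo oxa‑Michael closure, α‑iodination and HI loss, with DMSO re‑oxidising HI to I2) gives the flavone; benzyl and methyl ethers survive.

**Step 4**
Reactants: 2 1-[2,4-bis(benzyloxy)-6-hydroxyphenyl]ethan-1-one; 6 4-(methoxymethoxy)benzaldehyde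
Product: 7 (E)-1-[2,4-bis(benzyloxy)-6-hydroxyphenyl]-3-[4-(methoxymethoxy)phenyl]prop-2-en-1-one
Conditions: KOH (50% aq.), EtOH/THF, rt, 24 h
Reagents that add atoms: none
Why: Claisen–Schmidt condensation as in step 2; the MOM acetal is base‑stable and keeps the aldehyde electrophilic (a free 4‑phenoxide would deactivate it).

**Step 5**
Reactants: 7 (E)-1-[2,4-bis(benzyloxy)-6-hydroxyphenyl]-3-[4-(methoxymethoxy)phenyl]prop-2-en-1-one
Product: 9 5,7-bis(benzyloxy)-2-(4-hydroxyphenyl)-4H-chromen-4-one, via MOM-protected flavone 8 (not isolated)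
Conditions: I2 (10 mol%), DMSO, 130 °C; then 3 M HCl, MeOH/THF, 55 °C
Reagents that add atoms: none
Why: I2/DMSO oxidative cyclisation as in step 3, then acid‑catalysed methanolysis of the MOM acetal frees only the 4'-OH (any MOM loss during the cyclisation converges on the same product); benzyl ethers and the flavone are stable to HCl/MeOH.

**Step 6**
Reactants: 10 2-iodo-1,3,5-trimethoxybenzene
Product: 11 (2,4,6-trimethoxyphenyl)-λ3-iodanediyl diacetate
Conditions: mCPBA (1.1 equiv), AcOH/CH2Cl2, rt, dark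
Reagents that add atoms: acetic acid CC(=O)O
Why: Peracid oxidation of an aryl iodide to iodine(III) in acetic acid (standard (diacetoxyiodo)arene synthesis); the electron‑rich iodine is the most easily oxidised site and both acetate ligands come from the solvent.

**Step 7**
Reactants: 5 5,7-bis(benzyloxy)-2-(4-methoxyphenyl)-4H-chromen-4-one; 11 (2,4,6-trimethoxyphenyl)-λ3-iodanediyl diacetate; 9 5,7-bis(benzyloxy)-2-(4-hydroxyphenyl)-4H-chromen-4-one
Product: 13 5,7-bis(benzyloxy)-8-{4-[5,7-bis(benzyloxy)-4-oxo-4H-chromen-2-yl]phenoxy}-2-(4-methoxyphenyl)-4H-chromen-4-one, via aryl(TMP)iodonium trifluoroacetate 12 (not isolated)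
Conditions: 11 (1.2 equiv), CF3CO2H (1.5 equiv), HFIP/CH2Cl2, 0 °C → rt; evaporate; then 9 (1.2 equiv), K2CO3 (3 equiv), toluene/MeCN, 55 °C
Reagents that add atoms: none
Why: Proposed new method: a one‑flask formal dehydrogenative C–H/O–H etherification in which (i) the TFA/HFIP‑activated λ3‑iodane 11 is attacked in an SEAr‑type step by the most nucleophilic carbon of 5, C8 (the site where 5‑O‑alkylated 5,7‑dioxygenated flavones are halogenated; C6 is shielded by two benzyloxy groups and the B ring is deactivated by the chromone), giving diaryliodonium salt 12, and (ii) the phenoxide of 9 exchanges onto iodine and collapses by ligand coupling (three‑centre ipso attack) onto the flavonyl carbon, which is more electrophilic than the trimethoxyphenyl ipso carbon because it carries a meta acyl group and a vinylogous‑ester ring oxygen in place of a third methoxy donor, so 2‑iodo‑1,3,5‑trimethoxybenzene is expelled; neither aryl ligand has an ortho hydrogen, so aryne pathways are closed; the closest known reaction types are the acid/fluoroalcohol‑promoted condensation of arenes with (diacyloxyiodo)arenes to diaryliodonium salts and the metal‑free O‑arylation of phenols with aryl(trimethoxyphenyl)iodonium salts, neither of which has been shown on a flavone or with a transferring aryl group that is itself 2,4,6‑trioxygenated.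

**Step 8**
Reactants: 13 5,7-bis(benzyloxy)-8-{4-[5,7-bis(benzyloxy)-4-oxo-4H-chromen-2-yl]phenoxy}-2-(4-methoxyphenyl)-4H-chromen-4-one
Product: 14 5,7-dihydroxy-8-[4-(5,7-dihydroxy-4-oxo-4H-chromen-2-yl)phenoxy]-2-(4-methoxyphenyl)-4H-chromen-4-one
Conditions: H2 (1 atm), 10% Pd/C, THF/MeOH, rt
Reagents that add atoms: none
Why: Catalytic hydrogenolysis of the four aryl benzyl ethers; the aryl methyl ether, the diaryl ether and the chromone C2=C3 bonds are not reduced at 1 atm and room temperature.

**Compound list**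
1 | 1-(2,4,6-trihydroxyphenyl)ethan-1-one (phloroacetophenone) | CC(=O)c1c(O)cc(O)cc1O | starting material
2 | 1-[2,4-bis(benzyloxy)-6-hydroxyphenyl]ethan-1-one | CC(=O)c1c(O)cc(OCc2ccccc2)cc1OCc1ccccc1 | intermediate
3 | 4-methoxybenzaldehyde | COc1ccc(C=O)cc1 | starting material
4 | (E)-1-[2,4-bis(benzyloxy)-6-hydroxyphenyl]-3-(4-methoxyphenyl)prop-2-en-1-one | COc1ccc(/C=C/C(=O)c2c(O)cc(OCc3ccccc3)cc2OCc2ccccc2)cc1 | intermediate
5 | 5,7-bis(benzyloxy)-2-(4-methoxyphenyl)-4H-chromen-4-one | COc1ccc(-c2cc(=O)c3c(OCc4ccccc4)cc(OCc4ccccc4)cc3o2)cc1 | intermediate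
6 | 4-(methoxymethoxy)benzaldehyde | COCOc1ccc(C=O)cc1 | starting material
7 | (E)-1-[2,4-bis(benzyloxy)-6-hydroxyphenyl]-3-[4-(methoxymethoxy)phenyl]prop-2-en-1-one | COCOc1ccc(/C=C/C(=O)c2c(O)cc(OCc3ccccc3)cc2OCc2ccccc2)cc1 | intermediate
8 | 5,7-bis(benzyloxy)-2-[4-(methoxymethoxy)phenyl]-4H-chromen-4-one | COCOc1ccc(-c2cc(=O)c3c(OCc4ccccc4)cc(OCc4ccccc4)cc3o2)cc1 | intermediate
9 | 5,7-bis(benzyloxy)-2-(4-hydroxyphenyl)-4H-chromen-4-one | Oc1ccc(-c2cc(=O)c3c(OCc4ccccc4)cc(OCc4ccccc4)cc3o2)cc1 | intermediate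
10 | 2-iodo-1,3,5-trimethoxybenzene | COc1cc(OC)c(I)c(OC)c1 | starting material
11 | (2,4,6-trimethoxyphenyl)-λ3-iodanediyl diacetate | COc1cc(OC)c(I(OC(C)=O)OC(C)=O)c(OC)c1 | intermediate
12 | [5,7-bis(benzyloxy)-2-(4-methoxyphenyl)-4-oxo-4H-chromen-8-yl](2,4,6-trimethoxyphenyl)iodonium trifluoroacetate | COc1ccc(-c2cc(=O)c3c(OCc4ccccc4)cc(OCc4ccccc4)c([I+]c4c(OC)cc(OC)cc4OC)c3o2)cc1.[O-]C(=O)C(F)(F)F | intermediate
13 | 5,7-bis(benzyloxy)-8-{4-[5,7-bis(benzyloxy)-4-oxo-4H-chromen-2-yl]phenoxy}-2-(4-methoxyphenyl)-4H-chromen-4-one | COc1ccc(-c2cc(=O)c3c(OCc4ccccc4)cc(OCc4ccccc4)c(Oc4ccc(-c5cc(=O)c6c(OCc7ccccc7)cc(OCc7ccccc7)cc6o5)cc4)c3o2)cc1 | intermediate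
14 | 5,7-dihydroxy-8-[4-(5,7-dihydroxy-4-oxo-4H-chromen-2-yl)phenoxy]-2-(4-methoxyphenyl)-4H-chromen-4-one (CNP0295851.0) | COc1ccc(-c2cc(=O)c3c(O)cc(O)c(Oc4ccc(-c5cc(=O)c6c(O)cc(O)cc6o5)cc4)c3o2)cc1 | target

**Total step count:** 8. **Longest linear sequence:** 5 steps (steps 1, 2, 3, 7, 8; the arm through steps 1, 4, 5, 7, 8 is equally long).

**Three steps most likely to fail**

Step 7, the proposed new C8–H aryloxylation. The flavone A ring may be too weakly nucleophilic for the electron‑rich iodane 11. The ligand coupling may also transfer the trimethoxyphenyl group instead of the flavonyl group, which would give the trimethoxyphenyl ether of 9 and an 8‑iodoflavone. The fallback uses known chemistry only, sets out from compound 5 and comes back to the route at compound 13. NBS (1.05 equiv) in DMF at 0 °C → rt brominates 5 at C8, the usual site for 5‑O‑alkylated 5,7‑dioxygenated flavones, giving 5,7-bis(benzyloxy)-8-bromo-2-(4-methoxyphenyl)-4H-chromen-4-one F1. A copper‑catalysed Ullmann‑type diaryl ether coupling of F1 with phenol 9 (CuI 20 mol%, picolinic acid 40 mol%, K3PO4, DMSO, 110 °C) then gives 13. This fallback also makes step 6 unnecessary.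

Step 6, preparation of the electron‑rich diacetoxyiodoarene 11. Such trioxygenated λ3‑iodanes can be labile, and ring oxidation or self‑condensation may compete, so clean isolation is not assured. The fallback reverses the polarity of the iodonium assembly so that no iodine(III) has to be placed on the trimethoxyphenyl ring; it sets out from compound 5 and comes back at compound 13. NIS with catalytic TFA in MeCN gives 5,7-bis(benzyloxy)-8-iodo-2-(4-methoxyphenyl)-4H-chromen-4-one F2. Oxidation of F2 with mCPBA and TsOH·H2O in MeCN/CH2Cl2 gives 5,7-bis(benzyloxy)-8-[hydroxy(tosyloxy)-λ3-iodanyl]-2-(4-methoxyphenyl)-4H-chromen-4-one F3, which is not isolated. Adding 1,3,5‑trimethoxybenzene to F3 gives [5,7-bis(benzyloxy)-2-(4-methoxyphenyl)-4-oxo-4H-chromen-8-yl](2,4,6-trimethoxyphenyl)iodonium tosylate F4. Treating F4 with phenol 9 and K2CO3 under the second‑stage conditions of step 7 gives 13.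

Step 8, fourfold hydrogenolysis on a poorly soluble biflavone. Debenzylation may be incomplete, the C2=C3 bonds may be partly reduced to flavanones, or traces of aryl iodide carried over from step 7 may poison the catalyst. The fallback goes from compound 13 directly to compound 14 by Lewis‑acid debenzylation instead of hydrogenolysis: BCl3 (8 equiv) and pentamethylbenzene (12 equiv) in CH2Cl2 at −78 °C. The benzyl cations are trapped by the scavenger, and the aryl methyl ether and the diaryl ether are untouched at this temperature. No new compound is made on the way.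

**Further compounds**
F1 | step 7 | 5,7-bis(benzyloxy)-8-bromo-2-(4-methoxyphenyl)-4H-chromen-4-one | COc1ccc(-c2cc(=O)c3c(OCc4ccccc4)cc(OCc4ccccc4)c(Br)c3o2)cc1
F2 | step 6 | 5,7-bis(benzyloxy)-8-iodo-2-(4-methoxyphenyl)-4H-chromen-4-one | COc1ccc(-c2cc(=O)c3c(OCc4ccccc4)cc(OCc4ccccc4)c(I)c3o2)cc1
F3 | step 6 | 5,7-bis(benzyloxy)-8-[hydroxy(tosyloxy)-λ3-iodanyl]-2-(4-methoxyphenyl)-4H-chromen-4-one | COc1ccc(-c2cc(=O)c3c(OCc4ccccc4)cc(OCc4ccccc4)c(I(O)OS(=O)(=O)c4ccc(C)cc4)c3o2)cc1
F4 | step 6 | [5,7-bis(benzyloxy)-2-(4-methoxyphenyl)-4-oxo-4H-chromen-8-yl](2,4,6-trimethoxyphenyl)iodonium tosylate | COc1ccc(-c2cc(=O)c3c(OCc4ccccc4)cc(OCc4ccccc4)c([I+]c4c(OC)cc(OC)cc4OC)c3o2)cc1.Cc1ccc(S(=O)(=O)[O-])cc1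
F0 | step 8 | none | none
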